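The germacrane ring is disconnected at C3, the carbinol carbon that lies between the allylic CH2 C2 (beside the C1–C10 epoxide, which derives from an E alkene) and the alkenyl carbon C4 of the Z C4=C5 bond; at the ketone level this carbon can be CO trapped between an allyl electrophile at C2 and an alkenyl nucleophile at C4. One carbonylative Stille macrocyclisation thus forms C2–C3 and C3–C4 and closes the ten-membered carbocycle onto the finished trans-fused α-methylene γ-lactone. Its precursor is the seco lactone that already holds C6, C7 and C8, the C8 isovalerate, a Z C4 tributylstannyl alkene and an E allylic chloride at C2.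

Key step: step 18

Remark: atom numbers are germacrane numbers (ring C1–C10, lactone C12–O–C6, exocyclic C13, methyl C14 on C10, methyl C15 on C4). Compounds 1, 8, 9, 16 and 32 and all reagents are taken as commercial. The descriptors of C6 and C7 change along the route only because CIP rankings change (Sn or I on C4, the group on O8); no centre is inverted. C12 is carried as a tert-butyl ester only up to the Red-Al step, which reduces it, and is re-oxidised in the lactonisation.

Step 1
Reactants: 1 tert-butyl(but-3-yn-1-yloxy)dimethylsilane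
Product: 4 (2E)-5-(tert-butyldimethylsilyloxy)-3-methylpent-2-en-1-ol, via alkenylalane 2 (not isolated), via lithium alanate 3 (not isolated)
Conditions: Me3Al, Cp2ZrCl2 (cat.), CH2Cl2, 0 °C → rt; n-BuLi, THF, −78 °C; (CH2O)n, −78 °C → rt
Reagents that add atoms: trimethylaluminium C[Al](C)C; formaldehyde (as paraformaldehyde) C=O
Why: Negishi zirconium-catalysed carboalumination adds CH3 and Al syn across the terminal alkyne with Al at the terminus, and the derived alanate is hydroxymethylated by formaldehyde with retention, so the trisubstituted C1=C10 alkene is formed E (C2 cis to the C10 methyl).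

Step 2
Reactants: 4 (2E)-5-(tert-butyldimethylsilyloxy)-3-methylpent-2-en-1-ol
Product: 5 (2E)-5-(tert-butyldimethylsilyloxy)-1-(tert-butyldiphenylsilyloxy)-3-methylpent-2-ene
Conditions: TBDPSCl, imidazole, DMF, 0 °C → rt
Reagents that add atoms: tert-butyl(chloro)diphenylsilane CC(C)(C)[Si](Cl)(c1ccccc1)c1ccccc1
Why: Imidazole-promoted silylation of the primary allylic alcohol gives a TBDPS ether that survives the acid of step 3 and the hydride, Grignard and enolate steps, and can leave together with the O8 silyl group in step 15.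

Step 3
Reactants: 5 (2E)-5-(tert-butyldimethylsilyloxy)-1-(tert-butyldiphenylsilyloxy)-3-methylpent-2-ene
Product: 6 (3E)-5-(tert-butyldiphenylsilyloxy)-3-methylpent-3-en-1-ol
Conditions: PPTS (cat.), MeOH, rt
Reagents that add atoms: none
Why: Acid-catalysed methanolysis removes the primary TBS ether much faster than the bulkier primary TBDPS ether (selective desilylation).

Step 4
Reactants: 6 (3E)-5-(tert-butyldiphenylsilyloxy)-3-methylpent-3-en-1-ol
Product: 7 (3E)-5-(tert-butyldiphenylsilyloxy)-3-methylpent-3-enal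
Conditions: Dess–Martin periodinane, NaHCO3, CH2Cl2, 0 °C
Reagents that add atoms: none
Why: Dess–Martin oxidation under buffered, base-free conditions should give the β,γ-unsaturated aldehyde without migration of the alkene into conjugation, and 7 is used crude at once.

Step 5
Reactants: 8 4-tert-butoxy-4-oxobutanoic acid; 9 (4S)-4-benzyl-1,3-oxazolidin-2-one
Product: 11 tert-butyl 4-[(4S)-4-benzyl-2-oxo-1,3-oxazolidin-3-yl]-4-oxobutanoate, via mixed pivalic anhydride 10 (not isolated)
Conditions: PivCl, Et3N, THF, −20 °C; then 9, LiCl, −20 °C → rt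
Reagents that add atoms: none
Why: N-Acylation of the Evans oxazolidinone through the mixed pivalic anhydride (Et3N/LiCl protocol), in which the tert-butyl ester does not react.

Step 6
Reactants: 11 tert-butyl 4-[(4S)-4-benzyl-2-oxo-1,3-oxazolidin-3-yl]-4-oxobutanoate; 7 (3E)-5-(tert-butyldiphenylsilyloxy)-3-methylpent-3-enal
Product: 13 tert-butyl (3R,4R,6E)-3-[(4S)-4-benzyl-2-oxo-1,3-oxazolidine-3-carbonyl]-8-(tert-butyldiphenylsilyloxy)-4-hydroxy-6-methyloct-6-enoate, via boron enolate 12 (not isolated)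
Conditions: Bu2BOTf, i-Pr2NEt, CH2Cl2, 0 °C; then 7·Et2AlCl (premixed, CH2Cl2), −78 °C
Reagents that add atoms: none
Why: In the Lewis-acid-mediated anti variant of the Evans boron aldol, the Z boron enolate, chelated to the oxazolidinone carbonyl, is attacked on the face away from the benzyl group by the Et2AlCl-complexed aldehyde through an open antiperiplanar transition state, which should set C7 (R) by auxiliary control and C8 (R) anti to it; only the imide is enolised.

Step 7
Reactants: 13 tert-butyl (3R,4R,6E)-3-[(4S)-4-benzyl-2-oxo-1,3-oxazolidine-3-carbonyl]-8-(tert-butyldiphenylsilyloxy)-4-hydroxy-6-methyloct-6-enoate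
Product: 14 tert-butyl (3R,4R,6E)-8-(tert-butyldiphenylsilyloxy)-4-hydroxy-3-[methoxy(methyl)carbamoyl]-6-methyloct-6-enoate
Conditions: MeNH(OMe)·HCl, Me3Al, CH2Cl2, −20 → 0 °C
Reagents that add atoms: N,O-dimethylhydroxylamine hydrochloride CNOC.Cl
Why: Weinreb transamination of the imide by the aluminium amide, assisted by the free C8 hydroxyl as its aluminium alkoxide, releases the auxiliary without epimerising C7 and leaves the tert-butyl ester intact.

Step 8
Reactants: 14 tert-butyl (3R,4R,6E)-8-(tert-butyldiphenylsilyloxy)-4-hydroxy-3-[methoxy(methyl)carbamoyl]-6-methyloct-6-enoate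
Product: 15 tert-butyl (3R,4R,6E)-4-(tert-butyldimethylsilyloxy)-8-(tert-butyldiphenylsilyloxy)-3-[methoxy(methyl)carbamoyl]-6-methyloct-6-enoate
Conditions: TBSOTf, 2,6-lutidine, CH2Cl2, −78 °C
Reagents that add atoms: tert-butyldimethylsilyl trifluoromethanesulfonate CC(C)(C)[Si](C)(C)OS(=O)(=O)C(F)(F)F
Why: Silylation with the silyl triflate and 2,6-lutidine blocks O8, so that only O6 can close the lactone later and no β-alkoxide is present in the Grignard step.

Step 9
Reactants: 15 tert-butyl (3R,4R,6E)-4-(tert-butyldimethylsilyloxy)-8-(tert-butyldiphenylsilyloxy)-3-[methoxy(methyl)carbamoyl]-6-methyloct-6-enoate; 16 prop-1-ynylmagnesium bromide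
Product: 17 tert-butyl (3R,4R,6E)-3-(but-2-ynoyl)-4-(tert-butyldimethylsilyloxy)-8-(tert-butyldiphenylsilyloxy)-6-methyloct-6-enoate
Conditions: THF, 0 °C
Reagents that add atoms: none
Why: Weinreb ketone synthesis, in which the chelated tetrahedral magnesium adduct persists until work-up so that one alkynyl group is added and the tert-butyl ester is not attacked at 0 °C.

Step 10
Reactants: 17 tert-butyl (3R,4R,6E)-3-(but-2-ynoyl)-4-(tert-butyldimethylsilyloxy)-8-(tert-butyldiphenylsilyloxy)-6-methyloct-6-enoate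
Product: 18 tert-butyl (3S,4R,6E)-4-(tert-butyldimethylsilyloxy)-8-(tert-butyldiphenylsilyloxy)-3-[(1S)-1-hydroxybut-2-ynyl]-6-methyloct-6-enoate
Conditions: Ru[(S,S)-TsDPEN](p-cymene) (5 mol %), i-PrOH, rt
Reagents that add atoms: none
Why: Noyori asymmetric transfer hydrogenation of an α,β-acetylenic ketone is catalyst-controlled, so the (S,S) catalyst should give the (S)-propargylic alcohol at C6 irrespective of the C7 centre, and the base-free conditions avoid epimerisation at C7 and β-elimination of the silyloxy group.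

Step 11
Reactants: 18 tert-butyl (3S,4R,6E)-4-(tert-butyldimethylsilyloxy)-8-(tert-butyldiphenylsilyloxy)-3-[(1S)-1-hydroxybut-2-ynyl]-6-methyloct-6-enoate
Product: 20 (3S,4S,5Z)-3-[(1R,3E)-1-(tert-butyldimethylsilyloxy)-5-(tert-butyldiphenylsilyloxy)-3-methylpent-3-enyl]-6-iodohept-5-ene-1,4-diol, via cyclic alkenylalanate 19 (not isolated)
Conditions: Red-Al, THF, 0 °C → rt; EtOAc; I2, −78 → 0 °C
Reagents that add atoms: iodine II
Why: Red-Al hydroaluminates the propargylic alkoxide trans, with aluminium on C4 held cis to C6 in a five-membered alanate, and iodine cleaves the C–Al bond with retention to give the Z alkenyl iodide (hydroalumination–iodination of a propargylic alcohol); the same excess hydride reduces the tert-butyl ester to the C12 alcohol, so no carboxyl derivative has to survive this step.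

Step 12
Reactants: 20 (3S,4S,5Z)-3-[(1R,3E)-1-(tert-butyldimethylsilyloxy)-5-(tert-butyldiphenylsilyloxy)-3-methylpent-3-enyl]-6-iodohept-5-ene-1,4-diol
Product: 22 (4S,5S)-4-[(1R,3E)-1-(tert-butyldimethylsilyloxy)-5-(tert-butyldiphenylsilyloxy)-3-methylpent-3-enyl]-5-[(1Z)-2-iodoprop-1-enyl]oxolan-2-one, via lactol 21 (not isolated)
Conditions: TEMPO (cat.), PhI(OAc)2, CH2Cl2, rt
Reagents that add atoms: none
Why: TEMPO/PhI(OAc)2 oxidises the primary C12 alcohol selectively, the aldehyde is trapped by O6H as the five-membered lactol and this is oxidised on to the γ-lactone (oxidative lactonisation of a 1,4-diol); with O8 silylated only the 6,12-lactone can form, and its trans C6/C7 relationship follows from the centres set in steps 6 and 10.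

Step 13
Reactants: 22 (4S,5S)-4-[(1R,3E)-1-(tert-butyldimethylsilyloxy)-5-(tert-butyldiphenylsilyloxy)-3-methylpent-3-enyl]-5-[(1Z)-2-iodoprop-1-enyl]oxolan-2-one
Product: 23 (4S,5S)-4-[(1R,3E)-1-(tert-butyldimethylsilyloxy)-5-(tert-butyldiphenylsilyloxy)-3-methylpent-3-enyl]-5-[(1Z)-2-(tributylstannyl)prop-1-enyl]oxolan-2-one
Conditions: (Bu3Sn)2, PdCl2(PPh3)2 (cat.), THF, 60 °C
Reagents that add atoms: hexabutyldistannane CCCC[Sn](CCCC)(CCCC)[Sn](CCCC)(CCCC)CCCC
Why: Palladium-catalysed stannylation of the alkenyl iodide with the distannane (oxidative addition, Sn–Pd transmetalation, reductive elimination) proceeds with retention of the Z geometry, and it is placed before the acrylate and the allylic chloride exist because both would compete for palladium.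

Step 14
Reactants: 23 (4S,5S)-4-[(1R,3E)-1-(tert-butyldimethylsilyloxy)-5-(tert-butyldiphenylsilyloxy)-3-methylpent-3-enyl]-5-[(1Z)-2-(tributylstannyl)prop-1-enyl]oxolan-2-one
Product: 27 (4S,5S)-4-[(1R,3E)-1-(tert-butyldimethylsilyloxy)-5-(tert-butyldiphenylsilyloxy)-3-methylpent-3-enyl]-3-methylidene-5-[(1Z)-2-(tributylstannyl)prop-1-enyl]oxolan-2-one, via lithium enolate 24 (not isolated), via Mannich base 25 (not isolated), via ammonium iodide 26 (not isolated)
Conditions: LDA, THF, −78 °C; CH2=NMe2+ I−, −78 °C → rt; MeI, MeOH, rt; NaHCO3 (aq), EtOAc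
Reagents that add atoms: N,N-dimethylmethyleneiminium iodide (Eschenmoser's salt) C=[N+](C)C.[I-]
Why: α-Methylenation of the γ-lactone by Mannich reaction of its lithium enolate with Eschenmoser's salt, N-methylation and base-induced β-elimination of trimethylamine; the lactone is the only enolisable carbonyl at this stage and the alkenylstannane is inert to LDA and MeI.

Step 15
Reactants: 27 (4S,5S)-4-[(1R,3E)-1-(tert-butyldimethylsilyloxy)-5-(tert-butyldiphenylsilyloxy)-3-methylpent-3-enyl]-3-methylidene-5-[(1Z)-2-(tributylstannyl)prop-1-enyl]oxolan-2-one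
Product: 28 (4R,5S)-4-[(1R,3E)-1,5-dihydroxy-3-methylpent-3-enyl]-3-methylidene-5-[(1Z)-2-(tributylstannyl)prop-1-enyl]oxolan-2-one
Conditions: TBAF, AcOH, THF, 0 °C → rt
Reagents that add atoms: none
Why: Fluoride cleaves both silyl ethers while the C–Sn bond and the acrylate are left alone; buffering with acetic acid avoids alkoxide-induced translactonisation, and the trans 6,12-lactone is in any case the more stable regioisomer.

Step 16
Reactants: 28 (4R,5S)-4-[(1R,3E)-1,5-dihydroxy-3-methylpent-3-enyl]-3-methylidene-5-[(1Z)-2-(tributylstannyl)prop-1-enyl]oxolan-2-one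
Product: 30 (4R,5S)-4-[(1R,3E)-5-chloro-1-hydroxy-3-methylpent-3-enyl]-3-methylidene-5-[(1Z)-2-(tributylstannyl)prop-1-enyl]oxolan-2-one, via allylic mesylate 29 (not isolated)
Conditions: MsCl, s-collidine, LiCl, DMF, 0 °C
Reagents that add atoms: lithium chloride [Li+].[Cl-]
Why: Mesylation of the unhindered primary allylic alcohol with in situ SN2 displacement by chloride gives the allylic chloride without transposition or loss of E geometry, while the hindered secondary C8 alcohol is not sulfonylated and the mild base spares the alkenylstannane.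

Step 17
Reactants: 30 (4R,5S)-4-[(1R,3E)-5-chloro-1-hydroxy-3-methylpent-3-enyl]-3-methylidene-5-[(1Z)-2-(tributylstannyl)prop-1-enyl]oxolan-2-one
Product: 31 (1R,3E)-5-chloro-3-methyl-1-{(2S,3R)-4-methylidene-5-oxo-2-[(1Z)-2-(tributylstannyl)prop-1-enyl]oxolan-3-yl}pent-3-enyl 3-methylbutanoate
Conditions: (i-BuCO)2O, DMAP (cat.), pyridine, CH2Cl2, 0 °C → rt
Reagents that add atoms: 3-methylbutanoic anhydride CC(C)CC(=O)OC(=O)CC(C)C
Why: DMAP-catalysed acylation of the secondary C8 alcohol by the anhydride installs the isovalerate with retention at C8, and the allylic chloride and the stannane tolerate these conditions.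

Step 18
Reactants: 31 (1R,3E)-5-chloro-3-methyl-1-{(2S,3R)-4-methylidene-5-oxo-2-[(1Z)-2-(tributylstannyl)prop-1-enyl]oxolan-3-yl}pent-3-enyl 3-methylbutanoate; 32 carbon monoxide
Product: 33 (3aR,4R,6E,10Z,11aR)-6,10-dimethyl-3-methylidene-2,9-dioxo-2,3,3a,4,5,8,9,11a-octahydrocyclodeca[b]furan-4-yl 3-methylbutanoate
Conditions: Pd2(dba)3 (cat.), P(2-furyl)3, CO (4 atm), THF, 50 °C, slow addition, 2 mM
Reagents that add atoms: none
Why: Pd(0) ionises the primary allylic C2–Cl bond, CO inserts at the unhindered C2 terminus of the η3-allyl to give the C3 acylpalladium chloride, the Z C4 alkenylstannane transmetalates with retention and reductive elimination forms C3–C4; this is the carbonylative Stille coupling of an allyl halide with an alkenylstannane in its macrocyclising form. The ten-membered carbocycle closes in the last two events, by intramolecular transmetalation and reductive elimination at C3–C4, across the rigid trans-fused lactone that holds both arms on adjacent carbons. No stereocentre is created, C6, C7 and C8 are untouched, and both alkene geometries (1(10)E, 4Z) should be carried through. The step needs CO insertion to precede coupling and acylation at C2 rather than C10: direct allyl–alkenyl coupling would have to close a nine-membered ring and is further disfavoured by CO pressure, the hindered α-methyl alkenylstannane transmetalates slowly enough for insertion to be complete, and the tertiary C10 terminus is not carbonylated. The primary allylic chloride ionises far faster than the allylic lactone C6–O bond, the acrylate and the isovalerate do not take part, and high dilution limits oligomers.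

Step 19
Reactants: 33 (3aR,4R,6E,10Z,11aR)-6,10-dimethyl-3-methylidene-2,9-dioxo-2,3,3a,4,5,8,9,11a-octahydrocyclodeca[b]furan-4-yl 3-methylbutanoate
Product: 34 (3aR,4R,6E,9R,10Z,11aR)-9-hydroxy-6,10-dimethyl-3-methylidene-2-oxo-2,3,3a,4,5,8,9,11a-octahydrocyclodeca[b]furan-4-yl 3-methylbutanoate
Conditions: (S)-Me-CBS (0.5 equiv), catecholborane, toluene, −78 °C
Reagents that add atoms: none
Why: Corey–Bakshi–Shibata reduction, in which the α-methylalkenyl carbon C4 is the large and the C2 methylene the small ketone substituent, so the (S)-oxazaborolidine should deliver hydride to the face that gives the (3R) allylic alcohol under reagent control; catecholborane at −78 °C reduces the ketone 1,2 without touching the acrylate, the ester or the alkenes.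

Step 20
Reactants: 34 (3aR,4R,6E,9R,10Z,11aR)-9-hydroxy-6,10-dimethyl-3-methylidene-2-oxo-2,3,3a,4,5,8,9,11a-octahydrocyclodeca[b]furan-4-yl 3-methylbutanoate
Product: 35 CNP0300193.1 (1R,3R,6R,7R,8R,10R)-1,10-epoxy-3-hydroxy-8-(3-methylbutanoyloxy)germacra-4Z,11(13)-dien-12,6-olide
Conditions: mCPBA, NaHCO3, CH2Cl2, 0 °C
Reagents that add atoms: 3-chloroperbenzoic acid OOC(=O)c1cccc(Cl)c1
Why: Prilezhaev epoxidation of the strained E C1=C10 bond, the most nucleophilic alkene (C4=C5 is deactivated by its two allylic C–O bonds, C11=C13 is an acrylate), from the periphery of the preferred ring conformer should give the trans (1R,10R) epoxide found in natural 1,10-epoxy-heliangolides; bicarbonate prevents acid-induced transannular opening.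

Compound list
1 | tert-butyl(but-3-yn-1-yloxy)dimethylsilane | C#CCCO[Si](C)(C)C(C)(C)C | starting material
2 | [(1E)-4-(tert-butyldimethylsilyloxy)-2-methylbut-1-enyl]dimethylaluminium (alkenylalane) | C[Al](C)/C=C(\C)CCO[Si](C)(C)C(C)(C)C | intermediate
3 | lithium butyl[(1E)-4-(tert-butyldimethylsilyloxy)-2-methylbut-1-enyl]dimethylaluminate (lithium alanate) | [Li+].CCCC[Al-](C)(C)/C=C(\C)CCO[Si](C)(C)C(C)(C)C | intermediate
4 | (2E)-5-(tert-butyldimethylsilyloxy)-3-methylpent-2-en-1-ol | OC/C=C(\C)CCO[Si](C)(C)C(C)(C)C | intermediate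
5 | (2E)-5-(tert-butyldimethylsilyloxy)-1-(tert-butyldiphenylsilyloxy)-3-methylpent-2-ene | CC(C)(C)[Si](C)(C)OCC/C(C)=C/CO[Si](c1ccccc1)(c1ccccc1)C(C)(C)C | intermediate
6 | (3E)-5-(tert-butyldiphenylsilyloxy)-3-methylpent-3-en-1-ol | OCC/C(C)=C/CO[Si](c1ccccc1)(c1ccccc1)C(C)(C)C | intermediate
7 | (3E)-5-(tert-butyldiphenylsilyloxy)-3-methylpent-3-enal | O=CC/C(C)=C/CO[Si](c1ccccc1)(c1ccccc1)C(C)(C)C | intermediate
8 | 4-tert-butoxy-4-oxobutanoic acid (mono-tert-butyl succinate) | CC(C)(C)OC(=O)CCC(=O)O | starting material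
9 | (4S)-4-benzyl-1,3-oxazolidin-2-one | O=C1N[C@@H](Cc2ccccc2)CO1 | starting material
10 | 4-tert-butoxy-4-oxobutanoic pivalic anhydride (mixed pivalic anhydride) | CC(C)(C)OC(=O)CCC(=O)OC(=O)C(C)(C)C | intermediate
11 | tert-butyl 4-[(4S)-4-benzyl-2-oxo-1,3-oxazolidin-3-yl]-4-oxobutanoate | CC(C)(C)OC(=O)CCC(=O)N1C(=O)OC[C@@H]1Cc1ccccc1 | intermediate
12 | tert-butyl (3Z)-4-[(4S)-4-benzyl-2-oxo-1,3-oxazolidin-3-yl]-4-(dibutylboranyloxy)but-3-enoate (boron enolate) | CCCCB(CCCC)O/C(=C\CC(=O)OC(C)(C)C)N1C(=O)OC[C@@H]1Cc1ccccc1 | intermediate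
13 | tert-butyl (3R,4R,6E)-3-[(4S)-4-benzyl-2-oxo-1,3-oxazolidine-3-carbonyl]-8-(tert-butyldiphenylsilyloxy)-4-hydroxy-6-methyloct-6-enoate | CC(C)(C)OC(=O)C[C@H]([C@H](O)C/C(C)=C/CO[Si](c1ccccc1)(c1ccccc1)C(C)(C)C)C(=O)N1C(=O)OC[C@@H]1Cc1ccccc1 | intermediate
14 | tert-butyl (3R,4R,6E)-8-(tert-butyldiphenylsilyloxy)-4-hydroxy-3-[methoxy(methyl)carbamoyl]-6-methyloct-6-enoate | CON(C)C(=O)[C@H](CC(=O)OC(C)(C)C)[C@H](O)C/C(C)=C/CO[Si](c1ccccc1)(c1ccccc1)C(C)(C)C | intermediate
15 | tert-butyl (3R,4R,6E)-4-(tert-butyldimethylsilyloxy)-8-(tert-butyldiphenylsilyloxy)-3-[methoxy(methyl)carbamoyl]-6-methyloct-6-enoate | CON(C)C(=O)[C@H](CC(=O)OC(C)(C)C)[C@H](O[Si](C)(C)C(C)(C)C)C/C(C)=C/CO[Si](c1ccccc1)(c1ccccc1)C(C)(C)C | intermediate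
16 | prop-1-ynylmagnesium bromide | CC#C[Mg]Br | starting material
17 | tert-butyl (3R,4R,6E)-3-(but-2-ynoyl)-4-(tert-butyldimethylsilyloxy)-8-(tert-butyldiphenylsilyloxy)-6-methyloct-6-enoate | CC#CC(=O)[C@H](CC(=O)OC(C)(C)C)[C@H](O[Si](C)(C)C(C)(C)C)C/C(C)=C/CO[Si](c1ccccc1)(c1ccccc1)C(C)(C)C | intermediate
18 | tert-butyl (3S,4R,6E)-4-(tert-butyldimethylsilyloxy)-8-(tert-butyldiphenylsilyloxy)-3-[(1S)-1-hydroxybut-2-ynyl]-6-methyloct-6-enoate | CC#C[C@@H](O)[C@H](CC(=O)OC(C)(C)C)[C@H](O[Si](C)(C)C(C)(C)C)C/C(C)=C/CO[Si](c1ccccc1)(c1ccccc1)C(C)(C)C | intermediate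
19 | cyclic alkenylalanate: sodium aluminate in which Al carries C4 (cis to C6), the C6 and C12 alkoxides of reduced 18 and one 2-methoxyethoxide (representative structure) | [Na+].COCCO[Al-]12OCC[C@H]([C@H](O[Si](C)(C)C(C)(C)C)C/C(C)=C/CO[Si](c3ccccc3)(c3ccccc3)C(C)(C)C)[C@H](O1)C=C2C | intermediate
20 | (3S,4S,5Z)-3-[(1R,3E)-1-(tert-butyldimethylsilyloxy)-5-(tert-butyldiphenylsilyloxy)-3-methylpent-3-enyl]-6-iodohept-5-ene-1,4-diol | C/C(I)=C/[C@@H](O)[C@H](CCO)[C@H](O[Si](C)(C)C(C)(C)C)C/C(C)=C/CO[Si](c1ccccc1)(c1ccccc1)C(C)(C)C | intermediate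
21 | (4S,5S)-4-[(1R,3E)-1-(tert-butyldimethylsilyloxy)-5-(tert-butyldiphenylsilyloxy)-3-methylpent-3-enyl]-5-[(1Z)-2-iodoprop-1-enyl]oxolan-2-ol (lactol, both C2 epimers) | C/C(I)=C/[C@H]1OC(O)C[C@@H]1[C@H](O[Si](C)(C)C(C)(C)C)C/C(C)=C/CO[Si](c2ccccc2)(c2ccccc2)C(C)(C)C | intermediate
22 | (4S,5S)-4-[(1R,3E)-1-(tert-butyldimethylsilyloxy)-5-(tert-butyldiphenylsilyloxy)-3-methylpent-3-enyl]-5-[(1Z)-2-iodoprop-1-enyl]oxolan-2-one | C/C(I)=C/[C@H]1OC(=O)C[C@@H]1[C@H](O[Si](C)(C)C(C)(C)C)C/C(C)=C/CO[Si](c2ccccc2)(c2ccccc2)C(C)(C)C | intermediate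
23 | (4S,5S)-4-[(1R,3E)-1-(tert-butyldimethylsilyloxy)-5-(tert-butyldiphenylsilyloxy)-3-methylpent-3-enyl]-5-[(1Z)-2-(tributylstannyl)prop-1-enyl]oxolan-2-one | C/C(=C/[C@H]1OC(=O)C[C@@H]1[C@H](O[Si](C)(C)C(C)(C)C)C/C(C)=C/CO[Si](c2ccccc2)(c2ccccc2)C(C)(C)C)[Sn](CCCC)(CCCC)CCCC | intermediate
24 | lithium enolate of 23 | C/C(=C/[C@H]1OC(O[Li])=C[C@@H]1[C@H](O[Si](C)(C)C(C)(C)C)C/C(C)=C/CO[Si](c2ccccc2)(c2ccccc2)C(C)(C)C)[Sn](CCCC)(CCCC)CCCC | intermediate
25 | 3-(dimethylaminomethyl) derivative of 23 (Mannich base, both C3 epimers) | C/C(=C/[C@H]1OC(=O)C(CN(C)C)[C@@H]1[C@H](O[Si](C)(C)C(C)(C)C)C/C(C)=C/CO[Si](c2ccccc2)(c2ccccc2)C(C)(C)C)[Sn](CCCC)(CCCC)CCCC | intermediate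
26 | 3-(trimethylammoniomethyl) derivative of 23, iodide salt | C/C(=C/[C@H]1OC(=O)C(C[N+](C)(C)C)[C@@H]1[C@H](O[Si](C)(C)C(C)(C)C)C/C(C)=C/CO[Si](c2ccccc2)(c2ccccc2)C(C)(C)C)[Sn](CCCC)(CCCC)CCCC.[I-] | intermediate
27 | (4S,5S)-4-[(1R,3E)-1-(tert-butyldimethylsilyloxy)-5-(tert-butyldiphenylsilyloxy)-3-methylpent-3-enyl]-3-methylidene-5-[(1Z)-2-(tributylstannyl)prop-1-enyl]oxolan-2-one | C=C1C(=O)O[C@H](/C=C(/C)[Sn](CCCC)(CCCC)CCCC)[C@H]1[C@H](O[Si](C)(C)C(C)(C)C)C/C(C)=C/CO[Si](c1ccccc1)(c1ccccc1)C(C)(C)C | intermediate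
28 | (4R,5S)-4-[(1R,3E)-1,5-dihydroxy-3-methylpent-3-enyl]-3-methylidene-5-[(1Z)-2-(tributylstannyl)prop-1-enyl]oxolan-2-one | C=C1C(=O)O[C@H](/C=C(/C)[Sn](CCCC)(CCCC)CCCC)[C@H]1[C@H](O)C/C(C)=C/CO | intermediate
29 | (2E,5R)-5-hydroxy-3-methyl-5-{(2S,3R)-4-methylidene-5-oxo-2-[(1Z)-2-(tributylstannyl)prop-1-enyl]oxolan-3-yl}pent-2-enyl methanesulfonate | C=C1C(=O)O[C@H](/C=C(/C)[Sn](CCCC)(CCCC)CCCC)[C@H]1[C@H](O)C/C(C)=C/COS(C)(=O)=O | intermediate
30 | (4R,5S)-4-[(1R,3E)-5-chloro-1-hydroxy-3-methylpent-3-enyl]-3-methylidene-5-[(1Z)-2-(tributylstannyl)prop-1-enyl]oxolan-2-one | C=C1C(=O)O[C@H](/C=C(/C)[Sn](CCCC)(CCCC)CCCC)[C@H]1[C@H](O)C/C(C)=C/CCl | intermediate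
31 | (1R,3E)-5-chloro-3-methyl-1-{(2S,3R)-4-methylidene-5-oxo-2-[(1Z)-2-(tributylstannyl)prop-1-enyl]oxolan-3-yl}pent-3-enyl 3-methylbutanoate | C=C1C(=O)O[C@H](/C=C(/C)[Sn](CCCC)(CCCC)CCCC)[C@H]1[C@H](OC(=O)CC(C)C)C/C(C)=C/CCl | intermediate
32 | carbon monoxide | [C-]#[O+] | starting material
33 | (3aR,4R,6E,10Z,11aR)-6,10-dimethyl-3-methylidene-2,9-dioxo-2,3,3a,4,5,8,9,11a-octahydrocyclodeca[b]furan-4-yl 3-methylbutanoate (3-oxogermacra-1(10)E,4Z,11(13)-trien-12,6-olide 8-isovalerate) | C=C1C(=O)O[C@@H]2/C=C(/C)C(=O)C/C=C(\C)C[C@@H](OC(=O)CC(C)C)[C@@H]12 | intermediate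
34 | (3aR,4R,6E,9R,10Z,11aR)-9-hydroxy-6,10-dimethyl-3-methylidene-2-oxo-2,3,3a,4,5,8,9,11a-octahydrocyclodeca[b]furan-4-yl 3-methylbutanoate | C=C1C(=O)O[C@@H]2/C=C(/C)[C@H](O)C/C=C(\C)C[C@@H](OC(=O)CC(C)C)[C@@H]12 | intermediate
35 | CNP0300193.1, (1R,3R,6R,7R,8R,10R)-1,10-epoxy-3-hydroxy-8-(3-methylbutanoyloxy)germacra-4Z,11(13)-dien-12,6-olide | C=C1C(=O)O[C@@H]2/C=C(/C)[C@H](O)C[C@H]3O[C@]3(C)C[C@@H](OC(=O)CC(C)C)[C@@H]12 | target

Total step count: 20. Longest linear sequence: 19 steps (steps 1–4 and 6–20, from 1); step 5 is the only side branch.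

Steps most likely to fail

Step 18. Carbonylation may lag behind transmetalation, or intermolecular coupling may outrun ring closure, so that direct-coupled or oligomeric material forms; the β,γ-unsaturated ketone may also drift into conjugation. The fallback closes the same ring at C3–C4 by a Nozaki–Hiyama–Kishi reaction and sets out from 31. Palladium-catalysed reductive carbonylation of the allylic chloride (CO, Bu3SnH added slowly so that capture of the acylpalladium outruns conjugate reduction) gives the β,γ-unsaturated stannyl aldehyde F1. Iododestannylation (I2, CH2Cl2, 0 °C, retention) gives the Z iodo aldehyde F2. Cyclisation with CrCl2 and catalytic NiCl2 in DMSO/THF at high dilution should give 34 together with its C3 epimer F3, and Dess–Martin oxidation of the mixture converges on 33, where the route is rejoined.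

Step 6. Anti selectivity and facial control in the open transition state may erode, and the Lewis acid may isomerise the β,γ-unsaturated aldehyde. The fallback sets the two centres one after the other and sets out from 7. A catalytic enantioselective Mukaiyama acetate aldol with 1-methoxy-1-(trimethylsilyloxy)ethene and a chiral titanium(IV) Schiff-base catalyst (enantiomer chosen for the 3R adduct) gives the silyl ether F4, which acidic work-up converts into the β-hydroxy methyl ester F5. Fráter–Seebach alkylation of the dianion of F5 (LDA, 2.2 equiv, THF, −78 → −20 °C) with tert-butyl bromoacetate, which enters anti to the alkoxide of the chelated enolate, gives the anti hydroxy diester F6. Chemoselective Weinreb aminolysis of the methyl ester (MeNH(OMe)·HCl, i-PrMgCl, THF, −20 °C; the tert-butyl ester is inert) rejoins the route at 14.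

Step 20. Hydroxyl-directed epoxidation of the C4=C5 allylic alcohol may compete with attack on C1=C10, or the peracid may approach the other face of C1=C10.

Further compounds
F1 | step 18 | (1R,3E)-3-methyl-1-{(2S,3R)-4-methylidene-5-oxo-2-[(1Z)-2-(tributylstannyl)prop-1-enyl]oxolan-3-yl}-6-oxohex-3-enyl 3-methylbutanoate | C=C1C(=O)O[C@H](/C=C(/C)[Sn](CCCC)(CCCC)CCCC)[C@H]1[C@H](OC(=O)CC(C)C)C/C(C)=C/CC=O
F2 | step 18 | (1R,3E)-1-{(2S,3R)-2-[(1Z)-2-iodoprop-1-enyl]-4-methylidene-5-oxooxolan-3-yl}-3-methyl-6-oxohex-3-enyl 3-methylbutanoate | C=C1C(=O)O[C@H](/C=C(/C)I)[C@H]1[C@H](OC(=O)CC(C)C)C/C(C)=C/CC=O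
F3 | step 18 | (3aR,4R,6E,9S,10Z,11aR)-9-hydroxy-6,10-dimethyl-3-methylidene-2-oxo-2,3,3a,4,5,8,9,11a-octahydrocyclodeca[b]furan-4-yl 3-methylbutanoate (C3 epimer of 34) | C=C1C(=O)O[C@@H]2/C=C(/C)[C@@H](O)C/C=C(\C)C[C@@H](OC(=O)CC(C)C)[C@@H]12
F4 | step 6 | methyl (3R,5E)-7-(tert-butyldiphenylsilyloxy)-5-methyl-3-(trimethylsilyloxy)hept-5-enoate | COC(=O)C[C@H](O[Si](C)(C)C)C/C(C)=C/CO[Si](c1ccccc1)(c1ccccc1)C(C)(C)C
F5 | step 6 | methyl (3R,5E)-7-(tert-butyldiphenylsilyloxy)-3-hydroxy-5-methylhept-5-enoate | COC(=O)C[C@H](O)C/C(C)=C/CO[Si](c1ccccc1)(c1ccccc1)C(C)(C)C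
F6 | step 6 | 4-tert-butyl 1-methyl (2R)-2-[(1R,3E)-5-(tert-butyldiphenylsilyloxy)-1-hydroxy-3-methylpent-3-enyl]butanedioate | COC(=O)[C@H](CC(=O)OC(C)(C)C)[C@H](O)C/C(C)=C/CO[Si](c1ccccc1)(c1ccccc1)C(C)(C)C
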